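**Retrosynthetic overview**
- The strategy rests on C7 of the oxolane ring: it is benzylic, para to the C4 hydroxyl of ring B and bonded to the ring oxygen that C9' carries. The C7–O bond is therefore cut last, back to a ring B para-quinone methide of an open-chain triol that already carries the aryltetralin half.
- The C5–C5' biaryl bond between rings B and C is cut next (Suzuki–Miyaura), giving an open-chain boronate half and a bromo-aryltetralin half.
- Both halves come from one dioxolanone acid built on diisopropyl (S)-malate: a Fráter–Seebach benzylation sets C8, and a Seebach dioxolanone alkylation with the isovanillyl or the vanillyl bromide sets the quaternary carbinol C8'.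
- Ring order: the cyclohexane ring of the tetralin (quinone-methide Friedel–Crafts, step 19), then the biaryl bond (step 22), then the oxolane (step 24).

Key step: step 24

Remark: lignan numbering is used (C7–C9 on the ring B arm, C7'–C9' on the ring A arm, T1–T4 for the saturated tetralin carbons; ring A = 3-hydroxy-4-methoxyphenyl, ring B = aryl on C7, ring C = aryl on T1, ring D = benzo ring of the tetralin); the target SMILES is read as (7S,8R,8'S) in the oxolane and (T1 S, T2 S, T3 S) in the tetralin, and commercial diisopropyl (S)-malate is taken as the ester form of (S)-malic acid.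

**Step 1**
Reactants: 1 5-bromovanillin
Product: 2 4-(benzyloxy)-3-bromo-5-methoxybenzaldehyde
Conditions: BnBr, K2CO3, DMF, 60 °C
Reagents that add atoms: benzyl bromide, BrCc1ccccc1
Why: Williamson etherification of the phenoxide gives a benzyl ether that withstands the bases, acids and hydrides used before it is removed.

**Step 2**
Reactants: 2 4-(benzyloxy)-3-bromo-5-methoxybenzaldehyde
Product: 3 [4-(benzyloxy)-3-bromo-5-methoxyphenyl]methanol
Conditions: NaBH4, MeOH/THF, 0 °C
Reagents that add atoms: none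
Why: Borohydride reduction of the aldehyde leaves the aryl bromide and the benzyl ether untouched.

**Step 3**
Reactants: 3 [4-(benzyloxy)-3-bromo-5-methoxyphenyl]methanol
Product: 4 2-(benzyloxy)-1-bromo-5-(bromomethyl)-3-methoxybenzene
Conditions: PBr3, CH2Cl2, 0 °C
Reagents that add atoms: phosphorus tribromide, BrP(Br)Br
Why: The benzylic alcohol is converted to the bromide through its phosphite ester by bromide displacement.

**Step 4**
Reactants: 5 diisopropyl (S)-malate; 4 2-(benzyloxy)-1-bromo-5-(bromomethyl)-3-methoxybenzene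
Product: 7 diisopropyl (2S,3R)-3-[4-(benzyloxy)-3-bromo-5-methoxybenzyl]-2-hydroxysuccinate, via dilithium alkoxide enolate 6 (not isolated)
Conditions: LiN(SiMe3)2 (2.2 equiv), THF, −78 → −20 °C; then 4, −78 → 0 °C; aq. NH4Cl
Reagents that add atoms: none
Why: Fráter–Seebach alkylation, in which the lithium-chelated alkoxide enolate is benzylated on the face anti to the C2 ester group, should give mainly the anti (2S,3R) diester and so sets C8.

**Step 5**
Reactants: 7 diisopropyl (2S,3R)-3-[4-(benzyloxy)-3-bromo-5-methoxybenzyl]-2-hydroxysuccinate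
Product: 8 (2S,3R)-3-[4-(benzyloxy)-3-bromo-5-methoxybenzyl]-2-hydroxysuccinic acid
Conditions: KOH, H2O/MeOH, rt → 50 °C; then 2 M HCl
Reagents that add atoms: potassium hydroxide, [K+].[OH-]
Why: Saponification of both esters, in which the carboxylates formed protect C3 against epimerisation, frees the α-hydroxy acid needed for acetal formation.

**Step 6**
Reactants: 8 (2S,3R)-3-[4-(benzyloxy)-3-bromo-5-methoxybenzyl]-2-hydroxysuccinic acid
Product: 9 (2R)-3-[4-(benzyloxy)-3-bromo-5-methoxyphenyl]-2-[(2S,4S)-2-tert-butyl-5-oxo-1,3-dioxolan-4-yl]propanoic acid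
Conditions: t-BuCHO, TsOH·H2O (cat.), H2SO4 (cat.), pentane/CH2Cl2, reflux, Dean–Stark
Reagents that add atoms: pivalaldehyde, CC(C)(C)C=O
Why: Acid-catalysed acetalisation of the α-hydroxy acid prefers the five-membered dioxolanone over the six-membered dioxanone and, being reversible, should give the cis (2S) acetal as the thermodynamic isomer, which stores the C8' configuration.

**Step 7**
Reactants: 10 isovanillin
Product: 11 5-formyl-2-methoxyphenyl pivalate
Conditions: PivCl, Et3N, DMAP (cat.), CH2Cl2, 0 °C → rt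
Reagents that add atoms: pivaloyl chloride, CC(C)(C)C(=O)Cl
Why: O-Acylation of the phenol gives a hindered ester that tolerates the brief enolate alkylation at low temperature and is shed later by hydride.

**Step 8**
Reactants: 11 5-formyl-2-methoxyphenyl pivalate
Product: 12 5-(hydroxymethyl)-2-methoxyphenyl pivalate
Conditions: NaBH4, THF/MeOH, 0 °C
Reagents that add atoms: none
Why: Borohydride reduces the aldehyde much faster than the hindered aryl pivalate at 0 °C.

**Step 9**
Reactants: 12 5-(hydroxymethyl)-2-methoxyphenyl pivalate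
Product: 13 5-(bromomethyl)-2-methoxyphenyl pivalate
Conditions: PBr3, CH2Cl2, 0 °C
Reagents that add atoms: phosphorus tribromide, BrP(Br)Br
Why: Bromination of the benzylic alcohol through the phosphite ester gives the reactive benzylic bromide, to be used freshly prepared.

**Step 10**
Reactants: 9 (2R)-3-[4-(benzyloxy)-3-bromo-5-methoxyphenyl]-2-[(2S,4S)-2-tert-butyl-5-oxo-1,3-dioxolan-4-yl]propanoic acid; 13 5-(bromomethyl)-2-methoxyphenyl pivalate
Product: 15 (2R)-3-[4-(benzyloxy)-3-bromo-5-methoxyphenyl]-2-[(2S,4S)-2-tert-butyl-4-{[4-methoxy-3-(pivaloyloxy)phenyl]methyl}-5-oxo-1,3-dioxolan-4-yl]propanoic acid, via dilithium carboxylate enolate 14 (not isolated)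
Conditions: LiN(SiMe3)2 (2.3 equiv), THF, −78 °C; then 13, −78 → −30 °C; 1 M HCl
Reagents that add atoms: none
Why: Seebach alkylation with self-regeneration of the stereocentre, in which the planar dioxolanone enolate is benzylated anti to the tert-butyl group, replaces the former C–H with retention and should set the quaternary C8' with the two benzyl groups in the relative arrangement of the target.

**Step 11**
Reactants: 15 the dioxolanone acid of step 10
Product: 16 (2S,3S)-3-[4-(benzyloxy)-3-bromo-5-methoxybenzyl]-2-(3-hydroxy-4-methoxybenzyl)butane-1,2,4-triol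
Conditions: LiAlH4, THF, 0 °C → rt; aq. potassium sodium tartrate
Reagents that add atoms: none
Why: Hydride reduction converts the carboxylic acid and the dioxolanone carbonyl into the two primary alcohols (the acetal collapses to free the tertiary hydroxyl) and cleaves the aryl pivalate, while the aryl bromide and the benzyl ether should survive at or below room temperature.

**Step 12**
Reactants: 16 (2S,3S)-3-[4-(benzyloxy)-3-bromo-5-methoxybenzyl]-2-(3-hydroxy-4-methoxybenzyl)butane-1,2,4-triol
Product: 17 5-{(2S,3S)-3-[4-(benzyloxy)-3-bromo-5-methoxybenzyl]-2,4-dihydroxy-2-(hydroxymethyl)butyl}-2-methoxyphenyl pivalate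
Conditions: PivCl (1.05 equiv), K2CO3, acetone, 0 °C → rt
Reagents that add atoms: pivaloyl chloride, CC(C)(C)C(=O)Cl
Why: Only the phenol is deprotonated by carbonate, so the phenoxide should be acylated selectively in the presence of the neutral aliphatic hydroxyls (Schotten–Baumann-type chemoselective O-acylation).

**Step 13**
Reactants: 17 the ring A pivalate of step 12
Product: 18 5-{(2S,3S)-3-[4-(benzyloxy)-3-methoxy-5-(4,4,5,5-tetramethyl-1,3,2-dioxaborolan-2-yl)benzyl]-2,4-dihydroxy-2-(hydroxymethyl)butyl}-2-methoxyphenyl pivalate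
Conditions: B2pin2, PdCl2(dppf), KOAc, 1,4-dioxane, 85 °C
Reagents that add atoms: bis(pinacolato)diboron, CC1(C)OB(OC1(C)C)B1OC(C)(C)C(C)(C)O1
Why: Miyaura borylation of the aryl bromide with the weak base KOAc tolerates free hydroxyls and the aryl pivalate.

**Step 14**
Reactants: 19 vanillin
Product: 20 4-formyl-2-methoxyphenyl pivalate
Conditions: PivCl, Et3N, DMAP (cat.), CH2Cl2, 0 °C → rt
Reagents that add atoms: pivaloyl chloride, CC(C)(C)C(=O)Cl
Why: O-Acylation of the phenol installs the group that later keeps ring D from forming its own quinone methide while leaving the position para to the methoxy group nucleophilic.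

**Step 15**
Reactants: 20 4-formyl-2-methoxyphenyl pivalate
Product: 21 4-(hydroxymethyl)-2-methoxyphenyl pivalate
Conditions: NaBH4, THF/MeOH, 0 °C
Reagents that add atoms: none
Why: Chemoselective borohydride reduction of the aldehyde in the presence of the hindered aryl ester.

**Step 16**
Reactants: 21 4-(hydroxymethyl)-2-methoxyphenyl pivalate
Product: 22 4-(bromomethyl)-2-methoxyphenyl pivalate
Conditions: PBr3, CH2Cl2, 0 °C
Reagents that add atoms: phosphorus tribromide, BrP(Br)Br
Why: Bromination of the benzylic alcohol through the phosphite ester.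

**Step 17**
Reactants: 9 the dioxolanone acid of step 6; 22 4-(bromomethyl)-2-methoxyphenyl pivalate
Product: 24 (2R)-3-[4-(benzyloxy)-3-bromo-5-methoxyphenyl]-2-[(2S,4S)-2-tert-butyl-4-{[3-methoxy-4-(pivaloyloxy)phenyl]methyl}-5-oxo-1,3-dioxolan-4-yl]propanoic acid, via disodium carboxylate enolate 23 (not isolated)
Conditions: NaN(SiMe3)2 (2.3 equiv), THF, −78 °C; then 22, −78 → −50 °C; 1 M HCl
Reagents that add atoms: none
Why: Seebach dioxolanone alkylation anti to the tert-butyl group should set the quaternary carbinol carbon T3 of the tetralin half with retention; the more nucleophilic sodium enolate is used because bromide 22, which has an acyloxy and not a methoxy group para to the bromomethyl group, is a less reactive electrophile than 13.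

**Step 18**
Reactants: 24 the dioxolanone acid of step 17
Product: 25 (2R)-3-(3-bromo-4-hydroxy-5-methoxyphenyl)-2-[(2S,4S)-2-tert-butyl-4-{[3-methoxy-4-(pivaloyloxy)phenyl]methyl}-5-oxo-1,3-dioxolan-4-yl]propanoic acid
Conditions: BCl3 (4 equiv), pentamethylbenzene, CH2Cl2, −78 °C; then H2O
Reagents that add atoms: none
Why: Lewis-acid cleavage of the aryl benzyl ether, assisted by chelation to the neighbouring methoxy group and with pentamethylbenzene trapping the benzyl cation, spares the aryl bromide that hydrogenolysis would remove and should leave the pivalate and the dioxolanone intact at −78 °C.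

**Step 19**
Reactants: 25 the ring C phenol of step 18
Product: 27 (2S,4S,3'R,4'S)-4'-(3-bromo-4-hydroxy-5-methoxyphenyl)-2-tert-butyl-7'-methoxy-5-oxo-6'-(pivaloyloxy)-3',4'-dihydro-1'H-spiro[1,3-dioxolane-4,2'-naphthalene]-3'-carboxylic acid, via quinone methide 26 (not isolated)
Conditions: DDQ (1.05 equiv), CH2Cl2, 0 °C; then CF3CO2H, 0 °C → rt
Reagents that add atoms: none
Why: DDQ dehydrogenates the 4-hydroxybenzyl group of ring C to the para-quinone methide, and acid then triggers intramolecular Friedel–Crafts alkylation by the ring D carbon para to its methoxy group (the quinone-methide route to aryltetralin lignans), closing the six-membered ring with the aryl group pseudo-equatorial and trans to the neighbouring carboxyl, which sets T1 (S).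

**Step 20**
Reactants: 27 the spiro-dioxolanone aryltetralin acid of step 19
Product: 28 (2S,3S,4S)-4-(3-bromo-4-hydroxy-5-methoxyphenyl)-2,3-bis(hydroxymethyl)-7-methoxy-1,2,3,4-tetrahydronaphthalene-2,6-diol
Conditions: LiAlH4, THF, 0 → 40 °C; aq. potassium sodium tartrate
Reagents that add atoms: none
Why: Hydride reduction of the carboxylic acid and the dioxolanone gives the two hydroxymethyl groups and the tertiary alcohol and cleaves the pivalate, without touching a stereocentre or, at moderate temperature, the aryl bromide.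

**Step 21**
Reactants: 28 the bromo-aryltetralin triol diphenol of step 20
Product: 29 bis(pivalate) of 28 at the ring C and ring D phenols, (2S,3S,4S)
Conditions: PivCl (2.2 equiv), K2CO3, acetone, 0 °C → rt
Reagents that add atoms: pivaloyl chloride, CC(C)(C)C(=O)Cl
Why: Both phenols are acylated as their phenoxides in preference to the neutral aliphatic hydroxyls, as in step 12.

**Step 22**
Reactants: 18 the open-chain boronate; 29 the bromo-aryltetralin bis(pivalate)
Product: 30 C5–C5' biaryl with ring B O-benzyl, ring A O-pivalate, ring C O-pivalate and ring D O-pivalate, all six aliphatic hydroxyls free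
Conditions: Pd(OAc)2 (5 mol %), SPhos (10 mol %), K3PO4, 1,4-dioxane/H2O (10:1), 60 °C
Reagents that add atoms: none
Why: Suzuki–Miyaura coupling of two partners that each carry one ortho oxygen substituent is well served by the SPhos catalyst at moderate temperature, free hydroxyls are tolerated, and the biaryl axis with only two ortho substituents creates no stereogenic element.

**Step 23**
Reactants: 30 the ring B O-benzyl biaryl
Product: 31 the key-step precursor: open-chain (2S,3S)-butane-1,2,4-triol half with free ring B phenol and ring A pivalate, joined C5–C5' to the (2S,3S,4S)-aryltetralin triol bis(pivalate)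
Conditions: H2 (1 atm), Pd/C, EtOAc/EtOH, rt
Reagents that add atoms: none
Why: Hydrogenolysis removes the only benzyl ether under neutral conditions at a stage where no aryl halide and no other benzylic C–O bond is present, so the ring B phenol is freed without pivaloyl migration.

**Step 24**
Reactants: 31 the key-step precursor
Product: 33 tris(pivalate) of the target with the (7S,8R,8'S)-oxolane closed, via quinone methide 32 (not isolated)
Conditions: DDQ (1.0 equiv), 1,4-dioxane/CH2Cl2 (dry), 0 °C → rt, dark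
Reagents that add atoms: none
Why: DDQ complexes the only free phenol (ring B) and abstracts hydride from the para benzylic C7 methylene to give para-quinone methide 32. The primary C9' hydroxyl then adds to C7 in a 5-exo-trig oxa-conjugate addition that rearomatises ring B and closes the oxolane by the C7–O bond, whereas the C9 and C8' hydroxyls could only form oxetanes. The closest known reaction is the DDQ cyclisation of 4-hydroxybenzyl-substituted butanediols to 2-aryltetrahydrofuran lignans. The new stereocentre C7 is controlled by C8: attack anti to the C8 hydroxymethyl group should give the 7,8-trans (7S) isomer, which is also the more stable one, so any reversible reopening through the quinone methide converges on it. The step needs oxidation at C7 only; this is secured by the three pivalates, which block quinone methide formation at T1, T4 and on ring A and deactivate ring A toward Friedel–Crafts capture, and by using one equivalent of DDQ at low temperature to limit further oxidation of the product.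

**Step 25**
Reactants: 33 the target tris(pivalate)
Product: 34 the target CNP0252244.1
Conditions: K2CO3, MeOH (degassed), Ar, rt → 40 °C; aq. NH4Cl
Reagents that add atoms: none
Why: Carbonate-mediated methanolysis removes the three aryl pivalates under basic conditions that leave the acid-labile benzylic oxolane ether alone, and C7 is already in its more stable trans arrangement so a reversible opening through the phenoxide cannot scramble it.

**Compound list**
1 | 5-bromovanillin | COc1cc(C=O)cc(Br)c1O | starting material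
2 | 4-(benzyloxy)-3-bromo-5-methoxybenzaldehyde | COc1cc(C=O)cc(Br)c1OCc2ccccc2 | intermediate
3 | [4-(benzyloxy)-3-bromo-5-methoxyphenyl]methanol | COc1cc(CO)cc(Br)c1OCc2ccccc2 | intermediate
4 | 2-(benzyloxy)-1-bromo-5-(bromomethyl)-3-methoxybenzene | COc1cc(CBr)cc(Br)c1OCc2ccccc2 | intermediate
5 | diisopropyl (S)-malate | CC(C)OC(=O)C[C@H](O)C(=O)OC(C)C | starting material
6 | dilithium alkoxide enolate of 5 | CC(C)O/C([O-])=C/[C@H]([O-])C(=O)OC(C)C.[Li+].[Li+] | intermediate
7 | diisopropyl (2S,3R)-3-[4-(benzyloxy)-3-bromo-5-methoxybenzyl]-2-hydroxysuccinate | CC(C)OC(=O)[C@@H](O)[C@@H](Cc1cc(OC)c(OCc2ccccc2)c(Br)c1)C(=O)OC(C)C | intermediate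
8 | (2S,3R)-3-[4-(benzyloxy)-3-bromo-5-methoxybenzyl]-2-hydroxysuccinic acid | OC(=O)[C@@H](O)[C@@H](Cc1cc(OC)c(OCc2ccccc2)c(Br)c1)C(=O)O | intermediate
9 | (2R)-3-[4-(benzyloxy)-3-bromo-5-methoxyphenyl]-2-[(2S,4S)-2-tert-butyl-5-oxo-1,3-dioxolan-4-yl]propanoic acid (cis-dioxolanone) | O=C1O[C@@H](C(C)(C)C)O[C@H]1[C@@H](Cc2cc(OC)c(OCc3ccccc3)c(Br)c2)C(=O)O | intermediate
10 | isovanillin | COc1ccc(C=O)cc1O | starting material
11 | 5-formyl-2-methoxyphenyl pivalate | COc1ccc(C=O)cc1OC(=O)C(C)(C)C | intermediate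
12 | 5-(hydroxymethyl)-2-methoxyphenyl pivalate | COc1ccc(CO)cc1OC(=O)C(C)(C)C | intermediate
13 | 5-(bromomethyl)-2-methoxyphenyl pivalate | COc1ccc(CBr)cc1OC(=O)C(C)(C)C | intermediate
14 | dilithium carboxylate enolate of 9 | [O-]C1=C([C@@H](Cc2cc(OC)c(OCc3ccccc3)c(Br)c2)C(=O)[O-])O[C@H](C(C)(C)C)O1.[Li+].[Li+] | intermediate
15 | (2R)-3-[4-(benzyloxy)-3-bromo-5-methoxyphenyl]-2-[(2S,4S)-2-tert-butyl-4-{[4-methoxy-3-(pivaloyloxy)phenyl]methyl}-5-oxo-1,3-dioxolan-4-yl]propanoic acid | O=C1O[C@@H](C(C)(C)C)O[C@@]1(Cc2ccc(OC)c(OC(=O)C(C)(C)C)c2)[C@@H](Cc3cc(OC)c(OCc4ccccc4)c(Br)c3)C(=O)O | intermediate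
16 | (2S,3S)-3-[4-(benzyloxy)-3-bromo-5-methoxybenzyl]-2-(3-hydroxy-4-methoxybenzyl)butane-1,2,4-triol | OC[C@](O)(Cc1ccc(OC)c(O)c1)[C@H](CO)Cc2cc(OC)c(OCc3ccccc3)c(Br)c2 | intermediate
17 | 5-{(2S,3S)-3-[4-(benzyloxy)-3-bromo-5-methoxybenzyl]-2,4-dihydroxy-2-(hydroxymethyl)butyl}-2-methoxyphenyl pivalate | OC[C@](O)(Cc1ccc(OC)c(OC(=O)C(C)(C)C)c1)[C@H](CO)Cc2cc(OC)c(OCc3ccccc3)c(Br)c2 | intermediate
18 | 5-{(2S,3S)-3-[4-(benzyloxy)-3-methoxy-5-(4,4,5,5-tetramethyl-1,3,2-dioxaborolan-2-yl)benzyl]-2,4-dihydroxy-2-(hydroxymethyl)butyl}-2-methoxyphenyl pivalate | OC[C@](O)(Cc1ccc(OC)c(OC(=O)C(C)(C)C)c1)[C@H](CO)Cc2cc(OC)c(OCc3ccccc3)c(B4OC(C)(C)C(C)(C)O4)c2 | intermediate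
19 | vanillin | COc1cc(C=O)ccc1O | starting material
20 | 4-formyl-2-methoxyphenyl pivalate | COc1cc(C=O)ccc1OC(=O)C(C)(C)C | intermediate
21 | 4-(hydroxymethyl)-2-methoxyphenyl pivalate | COc1cc(CO)ccc1OC(=O)C(C)(C)C | intermediate
22 | 4-(bromomethyl)-2-methoxyphenyl pivalate | COc1cc(CBr)ccc1OC(=O)C(C)(C)C | intermediate
23 | disodium carboxylate enolate of 9 | [O-]C1=C([C@@H](Cc2cc(OC)c(OCc3ccccc3)c(Br)c2)C(=O)[O-])O[C@H](C(C)(C)C)O1.[Na+].[Na+] | intermediate
24 | (2R)-3-[4-(benzyloxy)-3-bromo-5-methoxyphenyl]-2-[(2S,4S)-2-tert-butyl-4-{[3-methoxy-4-(pivaloyloxy)phenyl]methyl}-5-oxo-1,3-dioxolan-4-yl]propanoic acid | O=C1O[C@@H](C(C)(C)C)O[C@@]1(Cc2ccc(OC(=O)C(C)(C)C)c(OC)c2)[C@@H](Cc3cc(OC)c(OCc4ccccc4)c(Br)c3)C(=O)O | intermediate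
25 | (2R)-3-(3-bromo-4-hydroxy-5-methoxyphenyl)-2-[(2S,4S)-2-tert-butyl-4-{[3-methoxy-4-(pivaloyloxy)phenyl]methyl}-5-oxo-1,3-dioxolan-4-yl]propanoic acid | O=C1O[C@@H](C(C)(C)C)O[C@@]1(Cc2ccc(OC(=O)C(C)(C)C)c(OC)c2)[C@@H](Cc3cc(OC)c(O)c(Br)c3)C(=O)O | intermediate
26 | ring C para-quinone methide of 25 (exocyclic alkene geometry not defined) | O=C1O[C@@H](C(C)(C)C)O[C@@]1(Cc2ccc(OC(=O)C(C)(C)C)c(OC)c2)[C@@H](C=C3C=C(OC)C(=O)C(Br)=C3)C(=O)O | intermediate
27 | (2S,4S,3'R,4'S)-4'-(3-bromo-4-hydroxy-5-methoxyphenyl)-2-tert-butyl-7'-methoxy-5-oxo-6'-(pivaloyloxy)-3',4'-dihydro-1'H-spiro[1,3-dioxolane-4,2'-naphthalene]-3'-carboxylic acid | COc1cc(cc(Br)c1O)[C@H]2c3cc(OC(=O)C(C)(C)C)c(OC)cc3C[C@]4(O[C@H](C(C)(C)C)OC4=O)[C@@H]2C(=O)O | intermediate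
28 | (2S,3S,4S)-4-(3-bromo-4-hydroxy-5-methoxyphenyl)-2,3-bis(hydroxymethyl)-7-methoxy-1,2,3,4-tetrahydronaphthalene-2,6-diol | COc1cc(cc(Br)c1O)[C@H]2c3cc(O)c(OC)cc3C[C@@](O)(CO)[C@@H]2CO | intermediate
29 | bis(pivalate) of 28 at the ring C and ring D phenols, (2S,3S,4S) | COc1cc(cc(Br)c1OC(=O)C(C)(C)C)[C@H]2c3cc(OC(=O)C(C)(C)C)c(OC)cc3C[C@@](O)(CO)[C@@H]2CO | intermediate
30 | C5–C5' biaryl: open-chain (2S,3S)-triol half (ring B O-benzyl, ring A O-pivalate) joined to the (2S,3S,4S)-aryltetralin triol bis(pivalate) | COc1ccc(C[C@@](O)(CO)[C@H](CO)Cc3cc(OC)c(OCc2ccccc2)c(-c4cc([C@H]5c6cc(OC(=O)C(C)(C)C)c(OC)cc6C[C@@](O)(CO)[C@@H]5CO)cc(OC)c4OC(=O)C(C)(C)C)c3)cc1OC(=O)C(C)(C)C | intermediate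
31 | key-step precursor: 30 with the ring B phenol free | COc1ccc(C[C@@](O)(CO)[C@H](CO)Cc3cc(OC)c(O)c(-c4cc([C@H]5c6cc(OC(=O)C(C)(C)C)c(OC)cc6C[C@@](O)(CO)[C@@H]5CO)cc(OC)c4OC(=O)C(C)(C)C)c3)cc1OC(=O)C(C)(C)C | intermediate
32 | ring B para-quinone methide of 31 (exocyclic alkene geometry not defined) | COc1ccc(C[C@@](O)(CO)[C@H](CO)C=C3C=C(OC)C(=O)C(c4cc([C@H]5c6cc(OC(=O)C(C)(C)C)c(OC)cc6C[C@@](O)(CO)[C@@H]5CO)cc(OC)c4OC(=O)C(C)(C)C)=C3)cc1OC(=O)C(C)(C)C | intermediate
33 | tris(pivalate) of the target, (7S,8R,8'S)-oxolane closed | COc1ccc(C[C@@]2(O)CO[C@H](c3cc(OC)c(O)c(-c4cc([C@H]5c6cc(OC(=O)C(C)(C)C)c(OC)cc6C[C@@](O)(CO)[C@@H]5CO)cc(OC)c4OC(=O)C(C)(C)C)c3)[C@H]2CO)cc1OC(=O)C(C)(C)C | intermediate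
34 | CNP0252244.1: (7S,8R,8'S)-oxolane half joined C5–C5' to the (2S,3S,4S)-aryltetralin half | COc1ccc(C[C@@]2(O)CO[C@H](c3cc(OC)c(O)c(-c4cc([C@H]5c6cc(O)c(OC)cc6C[C@@](O)(CO)[C@@H]5CO)cc(OC)c4O)c3)[C@H]2CO)cc1O | target

**Step count**
Total: 25 steps. Longest linear sequence: 15 steps (steps 1–6, 17–25).

**Steps most likely to fail**

Step 24 (key step). Hydride abstraction may also occur at the diarylmethine T1–H, the ring C pivaloyl group may migrate to the neighbouring free ring B phenol, the product may be oxidised further, and adventitious water may capture the quinone methide. The fallback closes the oxolane before the biaryl bond is made, on a substrate without the aryltetralin and without a neighbouring pivalate. It sets out from boronate 18: hydrogenolysis (H2, Pd/C) should give the phenol boronate F1, DDQ should oxidise it to the quinone methide F2, which cyclises to the oxolane boronate F3, and Suzuki–Miyaura coupling of F3 with bromide 29 (Pd(OAc)2, SPhos, K3PO4) comes back to the route at 33.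

Step 19. The aryltetralin formed still has a benzylic hydrogen para to the free phenol and may be oxidised further, the dioxolanone may be lost in acid, and the facial selectivity at T1 on the spiro-dioxolanone may be poor. The fallback moves the cyclisation to the dibenzylbutyrolactone, the substrate class on which the quinone-methide Friedel–Crafts closure is established. It sets out from 25: BH3·SMe2 reduces the carboxylic acid and acid-catalysed lactonisation onto the dioxolanone carbonyl should give the hydroxy lactone F4; DDQ gives the quinone methide F5, which CF3CO2H cyclises to the trans-fused aryltetralin lactone F6; LiAlH4 reduction of F6 comes back to the route at 28.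

Step 22. Pivaloyl groups may be hydrolysed or transferred under the basic aqueous conditions, the boronate may protodeboronate, and the hexol may slow the catalyst. The fallback unites the halves at the dioxolanone-acid stage, where loss of a pivalate or opening of a dioxolanone is without consequence because a global hydride reduction follows. It sets out from 15: Miyaura borylation should give the boronate acid F7, Suzuki–Miyaura coupling with bromophenol 27 the biaryl diacid F8, LiAlH4 the hexol F9 with three free phenols, and selective tripivaloylation of the phenoxides (PivCl, K2CO3) comes back to the route at 30.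

**Further compounds**
F1 | step 24 | 5-{(2S,3S)-2,4-dihydroxy-3-[4-hydroxy-3-methoxy-5-(4,4,5,5-tetramethyl-1,3,2-dioxaborolan-2-yl)benzyl]-2-(hydroxymethyl)butyl}-2-methoxyphenyl pivalate | OC[C@](O)(Cc1ccc(OC)c(OC(=O)C(C)(C)C)c1)[C@H](CO)Cc2cc(OC)c(O)c(B3OC(C)(C)C(C)(C)O3)c2
F2 | step 24 | ring B para-quinone methide of F1 | OC[C@](O)(Cc1ccc(OC)c(OC(=O)C(C)(C)C)c1)[C@H](CO)C=C2C=C(OC)C(=O)C(B3OC(C)(C)C(C)(C)O3)=C2
F3 | step 24 | 5-{[(3S,4R,5S)-3-hydroxy-5-[4-hydroxy-3-methoxy-5-(4,4,5,5-tetramethyl-1,3,2-dioxaborolan-2-yl)phenyl]-4-(hydroxymethyl)oxolan-3-yl]methyl}-2-methoxyphenyl pivalate | COc1ccc(C[C@@]2(O)CO[C@H](c3cc(OC)c(O)c(B4OC(C)(C)C(C)(C)O4)c3)[C@H]2CO)cc1OC(=O)C(C)(C)C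
F4 | step 19 | 4-{[(3S,4S)-4-(3-bromo-4-hydroxy-5-methoxybenzyl)-3-hydroxy-2-oxooxolan-3-yl]methyl}-2-methoxyphenyl pivalate | O=C1OC[C@H](Cc2cc(OC)c(O)c(Br)c2)[C@@]1(O)Cc3ccc(OC(=O)C(C)(C)C)c(OC)c3
F5 | step 19 | ring C para-quinone methide of F4 | O=C1OC[C@H](C=C2C=C(OC)C(=O)C(Br)=C2)[C@@]1(O)Cc3ccc(OC(=O)C(C)(C)C)c(OC)c3
F6 | step 19 | trans-fused aryltetralin hydroxy lactone (T1 aryl trans to T2, ring D O-pivalate) | COc1cc(cc(Br)c1O)[C@H]2c3cc(OC(=O)C(C)(C)C)c(OC)cc3C[C@@]4(O)C(=O)OC[C@H]24
F7 | step 22 | pinacol boronate of 15 (boron in place of bromine on ring B) | O=C1O[C@@H](C(C)(C)C)O[C@@]1(Cc2ccc(OC)c(OC(=O)C(C)(C)C)c2)[C@@H](Cc3cc(OC)c(OCc4ccccc4)c(B5OC(C)(C)C(C)(C)O5)c3)C(=O)O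
F8 | step 22 | C5–C5' biaryl bis(dioxolanone) diacid from F7 and 27 | O=C1O[C@@H](C(C)(C)C)O[C@@]1(Cc2ccc(OC)c(OC(=O)C(C)(C)C)c2)[C@@H](Cc3cc(OC)c(OCc4ccccc4)c(-c5cc(cc(OC)c5O)[C@H]6c7cc(OC(=O)C(C)(C)C)c(OC)cc7C[C@]8(O[C@H](C(C)(C)C)OC8=O)[C@@H]6C(=O)O)c3)C(=O)O
F9 | step 22 | biaryl hexol with ring B O-benzyl and the ring A, ring C and ring D phenols free | COc1ccc(C[C@@](O)(CO)[C@H](CO)Cc3cc(OC)c(OCc2ccccc2)c(-c4cc([C@H]5c6cc(O)c(OC)cc6C[C@@](O)(CO)[C@@H]5CO)cc(OC)c4O)c3)cc1O
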